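**Retrosynthetic overview**
1. Gravicycle ⇐ cleavage of two MOM ethers ⇐ late C–H hydroxylation of ring A ⇐ 22-membered macrocycle.
2. Macrocycle ⇐ intramolecular B-alkyl Suzuki coupling (ring A C–CH2 bond) ⇐ diaryl ether made by Cu-catalysed O-arylation of the ring B phenol with 1-bromo-3-iodobenzene.
3. Ring B phenol with the (R)-carbinol ⇐ key step: stereospecific 1,2-metallate rearrangement (aryl shift from boron to carbon) between a (−)-sparteine-derived lithiated C14 carbamate and a ring B bis-boronate, then oxidation of both C–B bonds.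
4. Ring B bis-boronate ⇐ resorcinol (MOM protection, ortho-lithiation/borylation, Ir C–H borylation); C14 carbamate ⇐ hept-6-en-1-ol + 7-bromohept-1-ene (sp3–sp3 Suzuki).
5. Ring order: both benzene rings are bought; the only ring formed is the macrocycle, closed in step 8.

Assumption: ring A is the chain-bearing 1,3,5-trisubstituted ring, ring B the 2,6-dihydroxy-1,4-phenylene ring; the SMILES is read as thirteen CH2 groups between the (R)-carbinol carbon and ring A (22-membered ring).

**Step 1**
Reactants: 1 resorcinol (benzene-1,3-diol)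
Product: 2 1,3-bis(methoxymethoxy)benzene
Conditions: NaH (2.4 equiv), MOMCl (2.4 equiv), DMF, 0 °C to rt
Reagents that add atoms: chloromethyl methyl ether, COCCl
Why: Williamson-type double O-alkylation (acetal protection); MOM directs the lithiation in step 2, survives the organolithium, Ir, Pd and Cu steps and is cleaved by dilute acid at the end.

**Step 2**
Reactants: 2 1,3-bis(methoxymethoxy)benzene
Product: 4 2-[2,6-bis(methoxymethoxy)phenyl]-4,4,5,5-tetramethyl-1,3,2-dioxaborolane, via [2,6-bis(methoxymethoxy)phenyl]lithium 3 (not isolated)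
Conditions: n-BuLi (1.1 equiv), THF, 0 °C to rt, 1.5 h; i-PrOBpin (1.3 equiv), −78 °C to rt; H2O
Reagents that add atoms: 2-isopropoxy-4,4,5,5-tetramethyl-1,3,2-dioxaborolane, CC(C)OB1OC(C)(C)C(C)(C)O1
Why: Directed ortho-metalation at the C–H flanked by two OMOM groups, then trapping with the borate ester, gives a di-ortho-shielded boronate that later serves as a masked phenol.

**Step 3**
Reactants: 4 2-[2,6-bis(methoxymethoxy)phenyl]-4,4,5,5-tetramethyl-1,3,2-dioxaborolane
Product: 5 2,2'-[2,6-bis(methoxymethoxy)-1,4-phenylene]bis(4,4,5,5-tetramethyl-1,3,2-dioxaborolane)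
Conditions: [Ir(OMe)(cod)]2 (1.5 mol%), dtbpy (3 mol%), B2pin2 (1.0 equiv), THF, 80 °C
Reagents that add atoms: bis(pinacolato)diboron, CC1(C)OB(OC1(C)C)B1OC(C)(C)C(C)(C)O1
Why: Sterically governed Ir-catalysed aromatic C–H borylation; the position para to the first boron is the only C–H without an ortho substituent.

**Step 4**
Reactants: 6 hept-6-en-1-ol
Product: 7 hept-6-en-1-yl N,N-diisopropylcarbamate
Conditions: NaH (1.2 equiv), i-Pr2NCOCl (1.1 equiv), THF, 0 °C to 60 °C
Reagents that add atoms: N,N-diisopropylcarbamoyl chloride, CC(C)N(C(C)C)C(Cl)=O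
Why: O-Carbamoylation installs the Hoppe carbamate, which directs the α-lithiation and is the leaving group of the 1,2-shift in step 6.

**Step 5**
Reactants: 7 hept-6-en-1-yl N,N-diisopropylcarbamate; 8 7-bromohept-1-ene
Product: 10 tetradec-13-en-1-yl N,N-diisopropylcarbamate, via B-alkyl-9-BBN 9 (not isolated)
Conditions: 9-BBN (1.0 equiv), THF, rt, 4 h; then 8 (1.1 equiv), Pd(OAc)2 (4 mol%), PCy3 (8 mol%), K3PO4·H2O (1.3 equiv), THF, rt
Reagents that add atoms: none
Why: Anti-Markovnikov hydroboration, then sp3–sp3 Suzuki–Miyaura coupling of the B-alkyl-9-BBN with the primary bromide (PCy3 outruns β-hydride elimination), joins two C7 units into the C14 chain.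

**Step 6**
Reactants: 10 tetradec-13-en-1-yl N,N-diisopropylcarbamate; 5 2,2'-[2,6-bis(methoxymethoxy)-1,4-phenylene]bis(4,4,5,5-tetramethyl-1,3,2-dioxaborolane)
Product: 14 (R)-4-(1-hydroxytetradec-13-en-1-yl)-2,6-bis(methoxymethoxy)phenol, via lithiated carbamate 11 (not isolated), via boronate complex 12 (not isolated), via bis(boronic ester) 13 (not isolated)
Conditions: s-BuLi (0.95 equiv), (−)-sparteine (1.0 equiv), Et2O, −78 °C, 5 h; 5 (1.1 equiv), −78 °C, 1 h, then 35 °C, 16 h; 2 M NaOH, 30% H2O2, THF, 0 °C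
Reagents that add atoms: hydrogen peroxide, OO
Why: Proposed new method: site-selective lithiation–borylation on an arene-1,4-diyl bis(pinacol boronate) — the (−)-sparteine-bound (S)-carbenoid 11 (pro-S deprotonation) should add with retention only to the unhindered boron, because the other boron is screened on both faces of its empty p orbital by the two ortho OMOM groups and made less Lewis acidic by them; in complex 12 the aryl group migrates from boron to carbon anti to the departing carbamate (stereospecific 1,2-metallate rearrangement, inversion at carbon) to give (R)-13, and one peroxide work-up oxidises both C–B bonds with retention (two further B-to-O 1,2-shifts), unmasking the hindered boronate as the phenol and fixing the (R)-carbinol; closest known reaction type: Hoppe–Aggarwal lithiation–borylation of aryl pinacol boronates and selective homologation of the less hindered boron in aliphatic bis(boronic esters).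

**Step 7**
Reactants: 14 (R)-4-(1-hydroxytetradec-13-en-1-yl)-2,6-bis(methoxymethoxy)phenol; 15 1-bromo-3-iodobenzene
Product: 16 (R)-1-[4-(3-bromophenoxy)-3,5-bis(methoxymethoxy)phenyl]tetradec-13-en-1-ol
Conditions: CuI (10 mol%), picolinic acid (20 mol%), K3PO4 (2 equiv), 15 (1.5 equiv), DMSO, 80 °C
Reagents that add atoms: none
Why: Ullmann-type Cu-catalysed O-arylation with a ligand that accepts di-ortho-substituted phenols; the C–I bond reacts far faster than C–Br and the secondary alcohol is much less nucleophilic than the phenoxide, so the stereocenter is untouched.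

**Step 8**
Reactants: 16 (R)-1-[4-(3-bromophenoxy)-3,5-bis(methoxymethoxy)phenyl]tetradec-13-en-1-ol
Product: 18 (R)-22-membered diaryl ether macrocycle lacking the ring A hydroxyl [ring A: 1,3-phenylene; ring B: 2,6-bis(methoxymethoxy)-1,4-phenylene; ring B carries CH(OH)(CH2)13 to ring A], via B-alkyl-9-BBN 17 (not isolated)
Conditions: 9-BBN (1.5 equiv), THF, 0 °C to rt; then syringe-pump addition to Pd(dppf)Cl2 (10 mol%), 3 M aq. NaOH (3 equiv), THF, 65 °C, final 2 mM
Reagents that add atoms: none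
Why: Hydroboration of the terminal alkene and intramolecular B-alkyl Suzuki–Miyaura coupling with the aryl bromide under high dilution close the strain-free 22-membered ring without touching the stereocenter.

**Step 9**
Reactants: 18 (R)-22-membered diaryl ether macrocycle lacking the ring A hydroxyl
Product: 20 ring B O,O'-bis(methoxymethyl) gravicycle [target skeleton with both ring B hydroxyls as OMOM ethers; ring A OH and (R)-carbinol OH free], via arylboronate 19 (not isolated)
Conditions: [Ir(OMe)(cod)]2 (3 mol%), dtbpy (6 mol%), B2pin2 (1.1 equiv), THF, 80 °C; then 2 M NaOH, 30% H2O2, 0 °C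
Reagents that add atoms: hydrogen peroxide, OO
Why: One-pot Ir-catalysed C–H borylation/oxidation: C5 of ring A is the only aromatic C–H without an ortho substituent (both ring B C–H bonds are flanked), the alcohol is capped in situ as O–Bpin, and peroxide turns the aryl boronate into the phenol by B-to-O 1,2-shift.

**Step 10**
Reactants: 20 ring B O,O'-bis(methoxymethyl) gravicycle
Product: 21 gravicycle
Conditions: 2 M aq. HCl, THF, 45 °C
Reagents that add atoms: none
Why: Acid-catalysed acetal hydrolysis of the two aryl MOM ethers; the benzylic carbinol is meta to both ring B oxygens and para to a twisted diaryl ether oxygen, so it does not ionise in dilute acid and keeps its (R) configuration.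

**Compound list**
1 | resorcinol (benzene-1,3-diol) | Oc1cccc(O)c1 | starting material
2 | 1,3-bis(methoxymethoxy)benzene | COCOc1cccc(OCOC)c1 | intermediate
3 | [2,6-bis(methoxymethoxy)phenyl]lithium | [Li]c1c(OCOC)cccc1OCOC | intermediate
4 | 2-[2,6-bis(methoxymethoxy)phenyl]-4,4,5,5-tetramethyl-1,3,2-dioxaborolane | COCOc1cccc(OCOC)c1B1OC(C)(C)C(C)(C)O1 | intermediate
5 | 2,2'-[2,6-bis(methoxymethoxy)-1,4-phenylene]bis(4,4,5,5-tetramethyl-1,3,2-dioxaborolane) | COCOc1cc(B2OC(C)(C)C(C)(C)O2)cc(OCOC)c1B1OC(C)(C)C(C)(C)O1 | intermediate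
6 | hept-6-en-1-ol | OCCCCCC=C | starting material
7 | hept-6-en-1-yl N,N-diisopropylcarbamate | C=CCCCCCOC(=O)N(C(C)C)C(C)C | intermediate
8 | 7-bromohept-1-ene | BrCCCCCC=C | starting material
9 | 7-(9-borabicyclo[3.3.1]nonan-9-yl)heptyl N,N-diisopropylcarbamate | CC(C)N(C(C)C)C(=O)OCCCCCCCB1C2CCCC1CCC2 | intermediate
10 | tetradec-13-en-1-yl N,N-diisopropylcarbamate | C=CCCCCCCCCCCCCOC(=O)N(C(C)C)C(C)C | intermediate
11 | (S)-1-lithiotetradec-13-en-1-yl N,N-diisopropylcarbamate, (−)-sparteine complex (diamine not drawn) | [Li][C@@H](CCCCCCCCCCCC=C)OC(=O)N(C(C)C)C(C)C | intermediate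
12 | lithium boronate complex: the (S)-1-(diisopropylcarbamoyloxy)tetradec-13-en-1-yl group bound to the unhindered boron of 5 | C=CCCCCCCCCCCC[C@@H](OC(=O)N(C(C)C)C(C)C)[B-]1(OC(C)(C)C(C)(C)O1)c1cc(OCOC)c(B2OC(C)(C)C(C)(C)O2)c(OCOC)c1.[Li+] | intermediate
13 | 2-{(1R)-1-[3,5-bis(methoxymethoxy)-4-(4,4,5,5-tetramethyl-1,3,2-dioxaborolan-2-yl)phenyl]tetradec-13-en-1-yl}-4,4,5,5-tetramethyl-1,3,2-dioxaborolane | C=CCCCCCCCCCCC[C@@H](B1OC(C)(C)C(C)(C)O1)c1cc(OCOC)c(B2OC(C)(C)C(C)(C)O2)c(OCOC)c1 | intermediate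
14 | (R)-4-(1-hydroxytetradec-13-en-1-yl)-2,6-bis(methoxymethoxy)phenol | C=CCCCCCCCCCCC[C@@H](O)c1cc(OCOC)c(O)c(OCOC)c1 | intermediate
15 | 1-bromo-3-iodobenzene | Brc1cccc(I)c1 | starting material
16 | (R)-1-[4-(3-bromophenoxy)-3,5-bis(methoxymethoxy)phenyl]tetradec-13-en-1-ol | C=CCCCCCCCCCCC[C@@H](O)c1cc(OCOC)c(Oc2cccc(Br)c2)c(OCOC)c1 | intermediate
17 | (R)-14-(9-borabicyclo[3.3.1]nonan-9-yl)-1-[4-(3-bromophenoxy)-3,5-bis(methoxymethoxy)phenyl]tetradecan-1-ol | C(CCCCCCCCCCCC[C@@H](O)c1cc(OCOC)c(Oc2cccc(Br)c2)c(OCOC)c1)B1C2CCCC1CCC2 | intermediate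
18 | (R)-22-membered diaryl ether macrocycle lacking the ring A hydroxyl; ring B hydroxyls as OMOM ethers, carbinol OH free | c1cc2cc(c1)Oc1c(OCOC)cc(cc1OCOC)[C@H](O)CCCCCCCCCCCCC2 | intermediate
19 | ring A C5 pinacol boronate of 18 with the carbinol capped as O-Bpin | CC1(C)OB(OC1(C)C)c1cc2cc(c1)Oc1c(OCOC)cc(cc1OCOC)[C@H](OB1OC(C)(C)C(C)(C)O1)CCCCCCCCCCCCC2 | intermediate
20 | ring B O,O'-bis(methoxymethyl) gravicycle (ring A OH and (R)-carbinol OH free) | Oc1cc2cc(c1)Oc1c(OCOC)cc(cc1OCOC)[C@H](O)CCCCCCCCCCCCC2 | intermediate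
21 | gravicycle | Oc1cc2cc(c1)Oc1c(O)cc(cc1O)[C@H](O)CCCCCCCCCCCCC2 | target

**Summary**
Total steps: 10. Longest linear sequence: 8 steps (1 → 2 → 4 → 5 → 14 → 16 → 18 → 20 → 21; steps 1, 2, 3, 6, 7, 8, 9, 10).

Three steps most likely to fail:

Step 6 (the proposed new reaction). The carbenoid could also attack the shielded boron, or the shielded boronate could be lost. The fallback uses known chemistry, sets out from 2 (with 10, through 11) and comes back at 14. Ir-catalysed C–H borylation of 2 ([Ir(OMe)(cod)]2, dtbpy, B2pin2, THF, 80 °C) gives 2-[3,5-bis(methoxymethoxy)phenyl]-4,4,5,5-tetramethyl-1,3,2-dioxaborolane F1. Ordinary lithiation–borylation of 11 with this single boronic ester gives the lithium boronate complex F2, which rearranges to the secondary boronic ester (R)-2-{1-[3,5-bis(methoxymethoxy)phenyl]tetradec-13-en-1-yl}-4,4,5,5-tetramethyl-1,3,2-dioxaborolane F3. Oxidation (NaOH, H2O2) gives (R)-1-[3,5-bis(methoxymethoxy)phenyl]tetradec-13-en-1-ol F4. n-BuLi (2.3 equiv)/TMEDA in THF at 0 °C then lithiates F4 between the two OMOM groups to the dilithio species F5, B(OMe)3 gives the dimethyl arylboronate lithium alkoxide F6, and H2O2 oxidation delivers 14.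

Step 7. The phenol is di-ortho-substituted, and hot base on a para-hydroxybenzylic alcohol could erode the stereocenter through a quinone methide. The fallback sets out from 15 and 14 and comes back at 16. Oxidation of 15 with mCPBA/TsOH·H2O (MeCN, 60 °C) gives 1-bromo-3-[hydroxy(tosyloxy)iodo]benzene F7, trapped in the same pot with 1,3,5-trimethoxybenzene as (3-bromophenyl)(2,4,6-trimethoxyphenyl)iodonium tosylate F8. Then 14 and F8 with K2CO3 in toluene at 40 °C give 16 by metal-free ligand coupling on iodine, the trimethoxyphenyl group staying on iodine.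

Step 8. Oligomerisation or protodeboronation could outrun the macrocyclisation. The fallback closes the ring at the diaryl ether bond instead; it sets out from 14 (with 15) and comes back at 18. Hydroboration of 14 with 9-BBN gives the B-alkyl-9-BBN F9, which is coupled at room temperature with 15 selectively at the C–I bond (Pd(dppf)Cl2, aq. NaOH) to (R)-4-[14-(3-bromophenyl)-1-hydroxytetradecyl]-2,6-bis(methoxymethoxy)phenol F10. Intramolecular Ullmann etherification (CuI, N,N-dimethylglycine, Cs2CO3, dioxane, 100 °C, 2 mM) then gives 18.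

**Further compounds**
F1 | step 6 | 2-[3,5-bis(methoxymethoxy)phenyl]-4,4,5,5-tetramethyl-1,3,2-dioxaborolane | COCOc1cc(OCOC)cc(c1)B1OC(C)(C)C(C)(C)O1
F2 | step 6 | lithium boronate complex of F1 with the (S)-1-(diisopropylcarbamoyloxy)tetradec-13-en-1-yl group | C=CCCCCCCCCCCC[C@@H](OC(=O)N(C(C)C)C(C)C)[B-]1(OC(C)(C)C(C)(C)O1)c1cc(OCOC)cc(OCOC)c1.[Li+]
F3 | step 6 | (R)-2-{1-[3,5-bis(methoxymethoxy)phenyl]tetradec-13-en-1-yl}-4,4,5,5-tetramethyl-1,3,2-dioxaborolane | C=CCCCCCCCCCCC[C@@H](B1OC(C)(C)C(C)(C)O1)c1cc(OCOC)cc(OCOC)c1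
F4 | step 6 | (R)-1-[3,5-bis(methoxymethoxy)phenyl]tetradec-13-en-1-ol | C=CCCCCCCCCCCC[C@@H](O)c1cc(OCOC)cc(OCOC)c1
F5 | step 6 | dilithio species: lithium (R)-1-[4-lithio-3,5-bis(methoxymethoxy)phenyl]tetradec-13-en-1-olate | C=CCCCCCCCCCCC[C@@H](O[Li])c1cc(OCOC)c([Li])c(OCOC)c1
F6 | step 6 | dimethyl arylboronate lithium alkoxide: lithium (R)-1-[4-(dimethoxyboryl)-3,5-bis(methoxymethoxy)phenyl]tetradec-13-en-1-olate | C=CCCCCCCCCCCC[C@@H](O[Li])c1cc(OCOC)c(B(OC)OC)c(OCOC)c1
F7 | step 7 | 1-bromo-3-[hydroxy(tosyloxy)iodo]benzene | OI(OS(=O)(=O)c1ccc(C)cc1)c1cccc(Br)c1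
F8 | step 7 | (3-bromophenyl)(2,4,6-trimethoxyphenyl)iodonium tosylate | COc1cc(OC)c([I+]c2cccc(Br)c2)c(OC)c1.Cc1ccc(cc1)S([O-])(=O)=O
F9 | step 8 | B-alkyl-9-BBN: (R)-4-[14-(9-borabicyclo[3.3.1]nonan-9-yl)-1-hydroxytetradecyl]-2,6-bis(methoxymethoxy)phenol | C(CCCCCCCCCCCC[C@@H](O)c1cc(OCOC)c(O)c(OCOC)c1)B1C2CCCC1CCC2
F10 | step 8 | (R)-4-[14-(3-bromophenyl)-1-hydroxytetradecyl]-2,6-bis(methoxymethoxy)phenol | Brc1cccc(CCCCCCCCCCCCC[C@@H](O)c2cc(OCOC)c(O)c(OCOC)c2)c1
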